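**Strategy**

Everything rests on disconnecting the bond between ring carbon C6 of the quinone and C1' of the nonadecenyl chain. The 2,5-dihydroxy-1,4-benzoquinone ring is a twofold vinylogous acid; with C3 already methylated, C6–H is its only free carbon and a soft, 1,3-dicarbonyl-like nucleophile. A proline-catalysed Knoevenagel condensation with in-situ Hantzsch-ester transfer hydrogenation (three-component reductive alkylation) therefore joins unprotected 2,5-dihydroxy-3-methyl-1,4-benzoquinone to (E)-nonadec-14-enal in one operation and gives the target directly; C1' arrives as the aldehyde carbon. The remote (E)-alkene is set beforehand by dissolving-metal reduction of an alkyne and is not touched by the key step.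

Key step: step 8

Remark: hydroxyquinones are written as their 2,5-dihydroxy-1,4-benzoquinone tautomers, and ring positions follow the numbering of the target (methyl on C3, side chain on C6).

**Route**

Step 1
Reactants: 1 tridecane-1,13-diol
Product: 2 13-bromotridecan-1-ol
Conditions: 48% aq. HBr (1.1 equiv), toluene, reflux
Reagents that add atoms: hydrobromic acid, Br
Why: Acid-promoted SN2 bromination of a primary alcohol; in the two-phase toluene/aqueous HBr system the lipophilic bromo alcohol is withdrawn from the acid phase, so monobromination of the symmetrical diol should dominate, and residual diol and dibromide are separable.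

Step 2
Reactants: 2 13-bromotridecan-1-ol, 3 hex-1-yne
Product: 5 nonadec-14-yn-1-ol, via hex-1-ynyllithium 4 (not isolated)
Conditions: hex-1-yne (2.5 equiv), n-BuLi (2.4 equiv), THF, −78 → 0 °C; then 2, DMPU, 0 °C → rt; aq. NH4Cl
Reagents that add atoms: none
Why: SN2 alkylation of a lithium acetylide by a primary bromide in a dipolar aprotic co-solvent; the excess acetylide absorbs the hydroxyl proton, and O-alkylation should not compete with the far more nucleophilic acetylide carbon.

Step 3
Reactants: 5 nonadec-14-yn-1-ol
Product: 6 (E)-nonadec-14-en-1-ol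
Conditions: Na, liq. NH3/THF, −33 °C; then NH4Cl
Reagents that add atoms: none
Why: Dissolving-metal reduction of an internal alkyne, in which stepwise electron transfer and protonation through the more stable trans-vinyl anion should give the (E)-alkene; the C14=C15 geometry of the target is set here.

Step 4
Reactants: 6 (E)-nonadec-14-en-1-ol
Product: 7 (E)-nonadec-14-enal
Conditions: TEMPO (10 mol%), PhI(OAc)2 (1.1 equiv), CH2Cl2, rt
Reagents that add atoms: none
Why: Oxoammonium-mediated (TEMPO/hypervalent iodine) oxidation of a primary alcohol, which should stop at the aldehyde under anhydrous conditions and leave the isolated (E)-alkene untouched.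

Step 5
Reactants: 8 1,2,4,5-tetramethoxybenzene
Product: 10 1,2,4,5-tetramethoxy-3-methylbenzene, via tetramethoxyphenyllithium 9 (not isolated)
Conditions: n-BuLi (1.05 equiv), TMEDA, THF, 0 °C; then MeI, −78 °C → rt
Reagents that add atoms: iodomethane, CI
Why: Directed ortho-metalation at a ring C–H flanked by two methoxy groups, followed by SN2 methylation of the aryllithium; one equivalent of base should keep the reaction at the mono-lithiated stage.

Step 6
Reactants: 10 1,2,4,5-tetramethoxy-3-methylbenzene
Product: 11 2,5-dimethoxy-3-methyl-1,4-benzoquinone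
Conditions: CAN (2.5 equiv), MeCN/H2O, 0 °C
Reagents that add atoms: water, O
Why: Cerium(IV) oxidative demethylation of a para-dimethoxyarene to the para-quinone; either para pair of methoxy groups gives the same 2,5-dimethoxy-3-methylquinone because of the substitution pattern.

Step 7
Reactants: 11 2,5-dimethoxy-3-methyl-1,4-benzoquinone
Product: 13 2,5-dihydroxy-3-methyl-1,4-benzoquinone, via disodium quinonediolate 12 (not isolated)
Conditions: 2 M aq. NaOH, THF, rt; then 2 M HCl
Reagents that add atoms: sodium hydroxide, [Na+].[OH-]
Why: Addition–elimination hydrolysis of the two vinylogous methyl esters, driven by formation of the resonance-stabilised dianion, which is protonated on acidification.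

Step 8
Reactants: 13 2,5-dihydroxy-3-methyl-1,4-benzoquinone, 7 (E)-nonadec-14-enal
Product: 15 2,5-dihydroxy-3-methyl-6-[(E)-nonadec-14-en-1-yl]-1,4-benzoquinone, via alkylidene trione 14 (not isolated)
Conditions: L-proline (20 mol%), Hantzsch ester (1.1 equiv), EtOH/CH2Cl2, rt
Reagents that add atoms: none
Why: Proline-catalysed Knoevenagel condensation of the aldehyde carbon with C6, the only unsubstituted ring carbon and the α-carbon of the vinylogous acid O=C1–C6(H)=C5–OH, should give the 6-alkylidene trione 14, an ortho-quinone-methide-like acceptor that takes up hydride from the Hantzsch ester at the exocyclic carbon and tautomerises back to the dihydroxyquinone. The closest known reaction type is the organocatalytic three-component reductive alkylation (Knoevenagel/transfer hydrogenation) of cyclic 1,3-dicarbonyls and hydroxyquinones, including 2-hydroxy-1,4-naphthoquinone and 2,5-dihydroxy-1,4-benzoquinone, with aliphatic aldehydes. No ring is closed and no stereocentre is created. The step needs C- over O-alkylation and a single alkylation, both secured because the electrophile is an aldehyde and C6 is the only free nucleophilic carbon. Addition of a second quinone to 14 should be suppressed by having the hydride donor present from the start. The isolated C14'=C15' alkene is unconjugated and inert to the Hantzsch ester, so its (E)-geometry is retained.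

**Compound list**

1 | tridecane-1,13-diol | OCCCCCCCCCCCCCO | starting material
2 | 13-bromotridecan-1-ol | OCCCCCCCCCCCCCBr | intermediate
3 | hex-1-yne | CCCCC#C | starting material
4 | hex-1-ynyllithium | [Li]C#CCCCC | intermediate
5 | nonadec-14-yn-1-ol | CCCCC#CCCCCCCCCCCCCCO | intermediate
6 | (E)-nonadec-14-en-1-ol | CCCC/C=C/CCCCCCCCCCCCCO | intermediate
7 | (E)-nonadec-14-enal | CCCC/C=C/CCCCCCCCCCCCC=O | intermediate
8 | 1,2,4,5-tetramethoxybenzene | COc1cc(OC)c(OC)cc1OC | starting material
9 | (2,3,5,6-tetramethoxyphenyl)lithium | [Li]c1c(OC)c(OC)cc(OC)c1OC | intermediate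
10 | 1,2,4,5-tetramethoxy-3-methylbenzene | COc1cc(OC)c(OC)c(C)c1OC | intermediate
11 | 2,5-dimethoxy-3-methyl-1,4-benzoquinone | COC1=CC(=O)C(OC)=C(C)C1=O | intermediate
12 | disodium 3-methyl-2,5-dioxido-1,4-benzoquinone | CC1=C([O-])C(=O)C=C([O-])C1=O.[Na+].[Na+] | intermediate
13 | 2,5-dihydroxy-3-methyl-1,4-benzoquinone | CC1=C(O)C(=O)C=C(O)C1=O | intermediate
14 | 5-hydroxy-6-methyl-3-[(E)-nonadec-14-en-1-ylidene]cyclohex-5-ene-1,2,4-trione (exocyclic C=C geometry not defined; removed in the same step) | O=C1C(O)=C(C)C(=O)C(=O)C1=CCCCCCCCCCCCC/C=C/CCCC | intermediate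
15 | 2,5-dihydroxy-3-methyl-6-[(E)-nonadec-14-en-1-yl]-1,4-benzoquinone | CCCC/C=C/CCCCCCCCCCCCCC1=C(O)C(=O)C(C)=C(O)C1=O | target

**Count and risks**

Total steps: 8. Longest linear sequence: 5 steps (1, 2, 3, 4, 8); the quinone branch (steps 5, 6, 7) joins at step 8.

Steps most likely to fail:

1. Step 8 (key step). The condensation may be slow because the dihydroxyquinone dissolves poorly; a second quinone may add to the alkylidene intermediate before hydride transfer; the aldehyde may undergo amine-catalysed self-aldol condensation. The fallback forms the same bond by a polar coupling at the arene oxidation level. It sets out from 6 and 10 and returns at 15. Alcohol 6 would be converted (CBr4, PPh3, CH2Cl2) into (E)-19-bromononadec-5-ene F1. Arene 10 would be lithiated at its last ring C–H (n-BuLi, TMEDA, THF) to (2,3,5,6-tetramethoxy-4-methylphenyl)lithium F2, which would be alkylated with F1 (THF/HMPA) to 1,2,4,5-tetramethoxy-3-methyl-6-[(E)-nonadec-14-en-1-yl]benzene F3. CAN oxidation would give 2,5-dimethoxy-3-methyl-6-[(E)-nonadec-14-en-1-yl]-1,4-benzoquinone F4, and hydrolysis (aq. NaOH, then HCl) would give 15.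

2. Step 6. The electron-rich arene may undergo oxidative aryl–aryl coupling at its unsubstituted position or over-oxidation instead of clean demethylation. The fallback avoids a one-electron oxidant. It sets out from 10 and returns at 13. Exhaustive demethylation with BBr3 (CH2Cl2, −78 °C → rt) would give 3-methylbenzene-1,2,4,5-tetrol F5, which should autoxidise during an aqueous work-up under air to 13, bypassing 11.

3. Step 3. The long-chain alkynol may dissolve poorly in ammonia, giving incomplete reduction, and prolonged exposure may cause over-reduction. The fallback brings in the (E)-alkene ready-made by a stereoretentive sp3–sp2 Suzuki–Miyaura coupling. It sets out from 2 and returns at 6. Silylation of 2 (TBSCl, imidazole, CH2Cl2) would give [(13-bromotridecyl)oxy](tert-butyl)dimethylsilane F6. Coupling with commercial (E)-hex-1-enylboronic acid (Pd(OAc)2, P(t-Bu)2Me, KOt-Bu, t-amyl alcohol, rt) would give tert-butyldimethyl{[(E)-nonadec-14-en-1-yl]oxy}silane F7, and TBAF (THF) would release 6.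

Further compounds
F1 | step 8 | (E)-19-bromononadec-5-ene | CCCC/C=C/CCCCCCCCCCCCCBr
F2 | step 8 | (2,3,5,6-tetramethoxy-4-methylphenyl)lithium | [Li]c1c(OC)c(OC)c(C)c(OC)c1OC
F3 | step 8 | 1,2,4,5-tetramethoxy-3-methyl-6-[(E)-nonadec-14-en-1-yl]benzene | CCCC/C=C/CCCCCCCCCCCCCc1c(OC)c(OC)c(C)c(OC)c1OC
F4 | step 8 | 2,5-dimethoxy-3-methyl-6-[(E)-nonadec-14-en-1-yl]-1,4-benzoquinone | CCCC/C=C/CCCCCCCCCCCCCC1=C(OC)C(=O)C(C)=C(OC)C1=O
F5 | step 6 | 3-methylbenzene-1,2,4,5-tetrol | Cc1c(O)c(O)cc(O)c1O
F6 | step 3 | [(13-bromotridecyl)oxy](tert-butyl)dimethylsilane | CC(C)(C)[Si](C)(C)OCCCCCCCCCCCCCBr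
F7 | step 3 | tert-butyldimethyl{[(E)-nonadec-14-en-1-yl]oxy}silane | CCCC/C=C/CCCCCCCCCCCCCO[Si](C)(C)C(C)(C)C
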